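## Retrosynthetic overview

1. Plakortolide K (20) ⇐ acid 19 (loss of CO2) ⇐ bridged lactone 17 (lactone exchange) ⇐ bridged keto peroxide 16 (Baeyer–Villiger). The lactone oxygen on C4 is traded for a ketone carbon that, with C1′ and C2′ of the side chain, forms a temporary cyclohexanone.
2. Enabling feature: in the 1,2-dioxane ring, C4 and C6 are both fully substituted and stand 1,3 across the C5 methylene. They carry the lactone oxygen and the side chain on the same ring face, so these cis groups can be tied into one carbocycle. A C4–C6 bond then makes C4–C5–C6 a donor–acceptor cyclopropane, and C3 is an acetal-level carbon next to O–O.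
3. Key disconnection: (3+3) annulation of cyclopropyl ketone 9 with the carbonyl-oxide equivalent 13. It makes the O–C6 bond, the C3–C4 bond and all three stereocentres at once.
4. 9 ⇐ 2,3-dimethylcyclopentenone (asymmetric reduction, directed cyclopropanation, oxidation, alkylation with 7). 13 ⇐ dimethyl (E)-hex-3-enedioate (ozonolysis in methanol, silylation).
5. Ring order: cyclopentene (bought), cyclopropane, then in the key step cyclohexanone plus 1,2-dioxane at the cost of the cyclopropane, then seven-membered lactone, then γ-lactone (carbocycle gone).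

Key step: step 8

Remark: positions follow plakortolide numbering (C1 lactone C=O, C2 CH2, C3 CH–OO, C4 C(CH3)–O, C5 CH2, C6 C(CH3)(chain)–OO, C1′, C2′ … along the chain). The sense of induction in step 1 is taken from the usual large/small model of the oxazaborolidine reduction.

## Route

Step 1
Reactants: 1 2,3-dimethylcyclopent-2-en-1-one
Product: 2 (R)-2,3-dimethylcyclopent-2-en-1-ol
Conditions: BH3·SMe2, (S)-1-methyl-3,3-diphenyltetrahydro-1H,3H-pyrrolo[1,2-c][1,3,2]oxazaborole (10 mol%), THF, −20 °C; MeOH, then aqueous work-up
Reagents that add atoms: none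
Why: Corey–Bakshi–Shibata reduction: the oxazaborolidine binds borane and ketone so that hydride reaches one carbonyl face only, the alkene-bearing side acting as the large group, which sets the carbinol centre as R.

Step 2
Reactants: 2 (R)-2,3-dimethylcyclopent-2-en-1-ol
Product: 3 (1S,2R,5R)-1,5-dimethylbicyclo[3.1.0]hexan-2-ol (OH and cyclopropane CH2 on the same face)
Conditions: Et2Zn, CH2I2, CH2Cl2, 0 °C to rt
Reagents that add atoms: diiodomethane, ICI
Why: Hydroxyl-directed Simmons–Smith cyclopropanation (Furukawa variant): the zinc carbenoid is delivered to the alkene face that carries the OH group, so the carbinol centre sets both quaternary ring-fusion centres.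

Step 3
Reactants: 3 (1S,2R,5R)-1,5-dimethylbicyclo[3.1.0]hexan-2-ol
Product: 4 (1S,5R)-1,5-dimethylbicyclo[3.1.0]hexan-2-one
Conditions: Dess–Martin periodinane, CH2Cl2, rt
Reagents that add atoms: none
Why: Dess–Martin oxidation of a secondary alcohol under neutral conditions leaves the cyclopropane and both quaternary centres untouched and turns the ring into a donor–acceptor cyclopropane.

Step 4
Reactants: 5 phenylmagnesium bromide; 6 1,10-diiododecane (excess)
Product: 7 (10-iododecyl)benzene
Conditions: Li2CuCl4 (3 mol%), THF, −10 °C
Reagents that add atoms: none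
Why: Copper-catalysed Kochi-type cross-coupling of a Grignard reagent with a primary alkyl iodide, in which the excess of 6 keeps the second iodide free.

Step 5
Reactants: 4 (1S,5R)-1,5-dimethylbicyclo[3.1.0]hexan-2-one; 7 (10-iododecyl)benzene
Product: 9 (1S,3S,5R)-1,5-dimethyl-3-(10-phenyldecyl)bicyclo[3.1.0]hexan-2-one (chain anti to the cyclopropane CH2), via lithium enolate 8 (not isolated)
Conditions: LiN(iPr)2, THF, −78 °C; then 7, DMPU, −78 to 0 °C
Reagents that add atoms: none
Why: Kinetic enolate alkylation: only C3 of 4 bears acidic hydrogens and the iodide should approach anti to the cyclopropane CH2, giving a centre that is erased again in step 11.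

Step 6
Reactants: 10 dimethyl (E)-hex-3-enedioate
Product: 12 methyl 3-hydroperoxy-3-methoxypropanoate (racemic), via carbonyl oxide 11 (not isolated)
Conditions: O3, CH2Cl2/MeOH, −78 °C; N2 purge, no reductant
Reagents that add atoms: ozone, [O-][O+]=O; methanol, CO
Why: Ozonolysis in methanol (Criegee mechanism): the symmetrical alkene can give only one carbonyl oxide, which methanol traps as the α-methoxy hydroperoxide, whose racemic centre is planarised in step 8.

Step 7
Reactants: 12 methyl 3-hydroperoxy-3-methoxypropanoate
Product: 13 methyl 3-methoxy-3-[(triethylsilyl)peroxy]propanoate (racemic)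
Conditions: Et3SiCl, imidazole, CH2Cl2, 0 °C
Reagents that add atoms: chlorotriethylsilane, CC[Si](Cl)(CC)CC
Why: O-Silylation of a hydroperoxide with a chlorosilane and imidazole is a standard protection and removes the acidic proton so that step 8 can run aprotically.

Step 8
Reactants: 9 (1S,3S,5R)-1,5-dimethyl-3-(10-phenyldecyl)bicyclo[3.1.0]hexan-2-one; 13 methyl 3-methoxy-3-[(triethylsilyl)peroxy]propanoate
Product: 16 methyl 2-[(1S,4R,5R,7S)-1,5-dimethyl-6-oxo-7-(10-phenyldecyl)-2,3-dioxabicyclo[3.3.1]nonan-4-yl]acetate, via peroxy silyl enol ether 14 (not isolated), via peroxycarbenium triflate 15 (not isolated)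
Conditions: Me3SiOSO2CF3 (20 mol%), 2,6-di-tert-butyl-4-methylpyridine (10 mol%), CH2Cl2, −78 to −30 °C
Reagents that add atoms: none
Why: Proposed new method: a Lewis-acid (3+3) annulation of a donor–acceptor cyclopropane with a carbonyl-oxide equivalent, in which Me3SiOSO2CF3 silylates the ketone oxygen of 9, the peroxide oxygen of 13 opens the activated ring at the fully substituted donor carbon (future C6) by homoconjugate addition and hands its Et3Si group to triflate to give the regiodefined silyl enol ether 14, the silyl triflate then removes the methoxy group, and the enol silane carbon (future C4) adds to the peroxycarbenium carbon (future C3) of 15, which regenerates the catalyst. The closest known reaction types are the (3+3) annulation of nitrones with donor–acceptor cyclopropanes, the halosilane opening of cyclopropyl ketones to γ-substituted silyl enol ethers, the coupling of silyl enol ethers with peroxycarbenium ions, and the annulation of silylperoxycarbenium ions with alkenes to 1,2-dioxolanes. The 1,2-dioxane is closed in a 6-(enolexo)-endo-trig mode, while the cyclohexanone is not closed but arises by cleavage of the bond shared by the three- and five-membered rings. C6 is set by backside (invertive) attack on the (5R) centre of 9, C4 by the bridge, since the tethered cation can reach only the enol face syn to the new C6–O bond, and C3 by a chair transition state of the (E)-peroxycarbenium ion that keeps the CH2CO2Me arm equatorial and thus cis to the ketone carbon. The step needs cleavage of the internal and not the peripheral cyclopropane bond, which is secured because the peripheral CH2 is flanked by two quaternary carbons and closed to substitution while only the internal donor carbon can carry positive charge, and it needs the more substituted enol silane, which the ring opening itself writes. Should ionisation run ahead of attack, the 10-phenyldecyl chain still shields the wrong ring face.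

Step 9
Reactants: 16 methyl 2-[(1S,4R,5R,7S)-1,5-dimethyl-6-oxo-7-(10-phenyldecyl)-2,3-dioxabicyclo[3.3.1]nonan-4-yl]acetate
Product: 17 methyl 2-[(1R,4S,6S,9R)-1,6-dimethyl-3-oxo-4-(10-phenyldecyl)-2,7,8-trioxabicyclo[4.3.1]decan-9-yl]acetate
Conditions: mCPBA, CH2Cl2, 0 °C to rt
Reagents that add atoms: 3-chloroperoxybenzoic acid, O=C(OO)c1cccc(Cl)c1
Why: Baeyer–Villiger oxidation: the fully substituted bridgehead carbon migrates in preference to the secondary carbon and with retention, which places the oxygen on C4 in the configuration of the target, and dialkyl peroxides tolerate peracids.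

Step 10
Reactants: 17 methyl 2-[(1R,4S,6S,9R)-1,6-dimethyl-3-oxo-4-(10-phenyldecyl)-2,7,8-trioxabicyclo[4.3.1]decan-9-yl]acetate
Product: 19 (2S)-2-{[(3S,4aR,7aR)-3,4a-dimethyl-6-oxohexahydrofuro[3,2-c][1,2]dioxin-3-yl]methyl}-12-phenyldodecanoic acid (plakortolide K with CO2H on C2′), via hydroxy acid 18 (not isolated)
Conditions: HCl (cat.), THF/H2O, 40 °C
Reagents that add atoms: water, O
Why: Acid-catalysed lactone hydrolysis followed by intramolecular transesterification: the freed tertiary alcohol on C4 lies cis to the CH2CO2Me arm on C3 and closes the five-membered lactone (5-exo-trig), which is favoured over return to the bridged seven-membered ring.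

Step 11
Reactants: 19 (2S)-2-{[(3S,4aR,7aR)-3,4a-dimethyl-6-oxohexahydrofuro[3,2-c][1,2]dioxin-3-yl]methyl}-12-phenyldodecanoic acid
Product: 20 plakortolide K, (3R,4R,6S)
Conditions: 9-mesityl-10-methylacridinium tetrafluoroborate (5 mol%), PhSSPh (10 mol%), iPr2NEt (20 mol%), CF3CH2OH, 450 nm LED, rt
Reagents that add atoms: none
Why: Photoredox hydrodecarboxylation of a carboxylic acid: the carboxylate is oxidised by the excited acridinium and loses CO2, and the secondary C2′ radical, too far from the O–O bond for a small-ring attack, takes a hydrogen atom from the thiol co-catalyst, which erases the auxiliary centre.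

## Compound list

1 | 2,3-dimethylcyclopent-2-en-1-one | CC1=C(C)C(=O)CC1 | starting material
2 | (R)-2,3-dimethylcyclopent-2-en-1-ol | CC1=C(C)CC[C@H]1O | intermediate
3 | (1S,2R,5R)-1,5-dimethylbicyclo[3.1.0]hexan-2-ol | C[C@]12CC[C@@H](O)[C@@]1(C)C2 | intermediate
4 | (1S,5R)-1,5-dimethylbicyclo[3.1.0]hexan-2-one | C[C@]12CCC(=O)[C@@]1(C)C2 | intermediate
5 | phenylmagnesium bromide | Br[Mg]c1ccccc1 | starting material
6 | 1,10-diiododecane | ICCCCCCCCCCI | starting material
7 | (10-iododecyl)benzene | ICCCCCCCCCCc1ccccc1 | intermediate
8 | lithium enolate of 4 | [Li+].C[C@]12CC=C([O-])[C@@]1(C)C2 | intermediate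
9 | (1S,3S,5R)-1,5-dimethyl-3-(10-phenyldecyl)bicyclo[3.1.0]hexan-2-one | C[C@]12C[C@H](CCCCCCCCCCc3ccccc3)C(=O)[C@@]1(C)C2 | intermediate
10 | dimethyl (E)-hex-3-enedioate | COC(=O)C/C=C/CC(=O)OC | starting material
11 | carbonyl oxide of methyl 3-oxopropanoate | COC(=O)CC=[O+][O-] | intermediate
12 | methyl 3-hydroperoxy-3-methoxypropanoate (racemic) | COC(=O)CC(OC)OO | intermediate
13 | methyl 3-methoxy-3-[(triethylsilyl)peroxy]propanoate (racemic) | COC(=O)CC(OC)OO[Si](CC)(CC)CC | intermediate
14 | methyl 3-({(1S,5S)-1,3-dimethyl-5-(10-phenyldecyl)-4-[(trimethylsilyl)oxy]cyclohex-3-en-1-yl}peroxy)-3-methoxypropanoate | C[C@]1(OOC(OC)CC(=O)OC)C[C@H](CCCCCCCCCCc2ccccc2)C(O[Si](C)(C)C)=C(C)C1 | intermediate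
15 | peroxycarbenium triflate derived from 14 by loss of methoxide | C[C@]1(O[O+]=CCC(=O)OC)C[C@H](CCCCCCCCCCc2ccccc2)C(O[Si](C)(C)C)=C(C)C1.[O-]S(=O)(=O)C(F)(F)F | intermediate
16 | methyl 2-[(1S,4R,5R,7S)-1,5-dimethyl-6-oxo-7-(10-phenyldecyl)-2,3-dioxabicyclo[3.3.1]nonan-4-yl]acetate | C[C@]1(C[C@@H]3CCCCCCCCCCc4ccccc4)C[C@@](C)(C3=O)[C@@H](CC(=O)OC)OO1 | intermediate
17 | methyl 2-[(1R,4S,6S,9R)-1,6-dimethyl-3-oxo-4-(10-phenyldecyl)-2,7,8-trioxabicyclo[4.3.1]decan-9-yl]acetate | C[C@]1(C[C@@H]3CCCCCCCCCCc4ccccc4)C[C@@](C)(OC3=O)[C@@H](CC(=O)OC)OO1 | intermediate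
18 | (2S)-2-{[(3S,5R,6R)-5-hydroxy-6-(2-methoxy-2-oxoethyl)-3,5-dimethyl-1,2-dioxan-3-yl]methyl}-12-phenyldodecanoic acid | C[C@]1(C[C@@H](C(=O)O)CCCCCCCCCCc2ccccc2)C[C@@](C)(O)[C@@H](CC(=O)OC)OO1 | intermediate
19 | (2S)-2-{[(3S,4aR,7aR)-3,4a-dimethyl-6-oxohexahydrofuro[3,2-c][1,2]dioxin-3-yl]methyl}-12-phenyldodecanoic acid | C[C@]1(C[C@@H](C(=O)O)CCCCCCCCCCc2ccccc2)C[C@@]2(C)OC(=O)C[C@H]2OO1 | intermediate
20 | plakortolide K | C[C@]1(CCCCCCCCCCCCc2ccccc2)C[C@@]2(C)OC(=O)C[C@H]2OO1 | target

## Step count and risks

Total step count: 11. Longest linear sequence: 8 (steps 1, 2, 3, 5, 8, 9, 10, 11).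

Steps most likely to fail:

**1. Step 8 (proposed new method).**
- What may go wrong: opening of the peripheral instead of the internal cyclopropane bond; full ionisation before the peroxide attacks, with loss of the stereochemical information at C6; proton loss from the peroxycarbenium ion before ring closure.
- Fallback, from 9 back to 16, using the two bond formations as separate known reactions: Me3SiI in CH2Cl2 at −78 °C (known homoconjugate opening of cyclopropyl ketones) should give {[(4S,6S)-4-iodo-2,4-dimethyl-6-(10-phenyldecyl)cyclohex-1-en-1-yl]oxy}trimethylsilane F1. The tertiary iodide then alkylates hydroperoxide 12 under AgOSO2CF3 and 2,6-di-tert-butylpyridine. This is the known silver-promoted peroxide synthesis from tertiary halides, and the ring side chain should guide entry to the opposite face. The product is 14, now isolated. Catalytic Me3SiOSO2CF3 at −78 °C closes 14 to 16 by the known coupling of a silyl enol ether with a peroxycarbenium ion.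

**2. Step 10.**
- What may go wrong: alkyl–oxygen ionisation at the tertiary C4 next to the peroxide-bearing C3 under aqueous acid, followed by fragmentation of the O–O bond, or incomplete opening of the hindered bridged lactone.
- Fallback, from 16 back to 19, replacing attack of water by an internal acyl shuttle: pig liver esterase at pH 7 should hydrolyse only the unhindered methyl ester to 2-[(1S,4R,5R,7S)-1,5-dimethyl-6-oxo-7-(10-phenyldecyl)-2,3-dioxabicyclo[3.3.1]nonan-4-yl]acetic acid F2. Baeyer–Villiger oxidation with mCPBA gives 2-[(1R,4S,6S,9R)-1,6-dimethyl-3-oxo-4-(10-phenyldecyl)-2,7,8-trioxabicyclo[4.3.1]decan-9-yl]acetic acid F3. In warm toluene with a trace of camphorsulfonic acid, the free acid of F3 attacks the lactone carbonyl. The mixed anhydride formed is then captured by the released C4 alcohol, and the compound isomerises to 19.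

**3. Step 11.**
- What may go wrong: reduction of the peroxide by thiolate or by the reduced photocatalyst, base-induced retro-oxa-Michael opening at C3, or oxidation of the terminal arene instead of the carboxylate.
- Fallback, from 19 back to 20, by a neutral radical chain without photocatalyst or amine (Barton decarboxylation): dicyclohexylcarbodiimide and 1-hydroxypyridine-2(1H)-thione in the dark should give the 2-thioxopyridin-1(2H)-yl ester of 19 F4. Irradiation with a tungsten lamp in the presence of t-BuSH then gives 20.

## Further compounds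

F1 | step 8 | {[(4S,6S)-4-iodo-2,4-dimethyl-6-(10-phenyldecyl)cyclohex-1-en-1-yl]oxy}trimethylsilane | C[C@]1(I)C[C@H](CCCCCCCCCCc2ccccc2)C(O[Si](C)(C)C)=C(C)C1
F2 | step 10 | 2-[(1S,4R,5R,7S)-1,5-dimethyl-6-oxo-7-(10-phenyldecyl)-2,3-dioxabicyclo[3.3.1]nonan-4-yl]acetic acid | C[C@]1(C[C@@H]3CCCCCCCCCCc4ccccc4)C[C@@](C)(C3=O)[C@@H](CC(=O)O)OO1
F3 | step 10 | 2-[(1R,4S,6S,9R)-1,6-dimethyl-3-oxo-4-(10-phenyldecyl)-2,7,8-trioxabicyclo[4.3.1]decan-9-yl]acetic acid | C[C@]1(C[C@@H]3CCCCCCCCCCc4ccccc4)C[C@@](C)(OC3=O)[C@@H](CC(=O)O)OO1
F4 | step 11 | 2-thioxopyridin-1(2H)-yl ester of 19 | C[C@]1(C[C@@H](C(=O)On3ccccc3=S)CCCCCCCCCCc2ccccc2)C[C@@]2(C)OC(=O)C[C@H]2OO1
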